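In a one-step world starting material and reagent go on to target until one of them ends, yet elm, the flask asked about, stands at 18.8% target after 10.0 h, with 11 mM of reagent charged against 10 mM of starting material.

| flask | starting material | second substrate | reagent | free catalyst | remark | time |
|---|---|---|---|---|---|---|
| elm | 10 mM | 5 mM | 11 mM | 17 µM | the very flask that is asked about, followed so far |  |
| cedar | 6.7 mM | 5 mM | 11 mM | 17 µM | run made earlier |  |
| flask | 10 mM | 5.00 mM | 11.0 mM | 17 µM |  | 10 h |

| run | time / h | target / % |
|---|---|---|
| elm | 0.833 | 8.6 |
| elm | 2.00 | 13.1 |
| elm | 4.00 | 17.9 |
| elm | 10.0 | 18.8 |
| cedar | 0.250 | 3.0 |
| cedar | 0.667 | 7.3 |
| cedar | 1.50 | 12.6 |
| cedar | 4.00 | 19.5 |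

(standard deviation of a reading: 0.5 percentage points)

- north-east: at 10 h take out 90% of the target then present, then wait 10 h
- north: at 10 h add reagent, 100% of the amount charged, then wait 10 h
- north-west: change nothing and wait 10 h more
- south-west: at 10 h add free catalyst, 100% of the amount charged, then wait 10 h

* target, in percent of the starting material first charged, at 10 h
* the option that brings most further target ("none" if no option brings more than 2 percentage points) (north-east / north / north-west / south-west / none)
* target present, with what was taken out counted in, in percent of the starting material first charged, after north
* target present, with what was taken out counted in, in percent of the starting material first charged, after south-west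

- target taken out counts as made
- additions bring no volume worth counting

Two chemists read these runs and agree on one point. Elm charges 1.49 times the starting material of cedar, yet the target percentages end close together. So both take the rate as pseudo-first-order in starting material, multiplied by an activity that falls with time and is shared by the two runs. What is then nearly constant is a percentage-free number. Elm's last reading gives 0.208 for the dose D, defined as minus the natural logarithm of the share of starting material not turned into target. Cedar's reading at 4.00 h gives 0.217.

They part over what pays for D. The reagent side says reagent ran out through an unseen wasteful route. Counting one reagent per target, that route must have taken 9.12 mM in elm. Fresh reagent then buys a second D, which carries target to 34.1% after north.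

The catalyst side says free catalyst is lost with time. That asks only 17 µM to vanish, far less than the reagent side's waste.

I hold with the catalyst side, and that is my own reckoning. Elm stays near its last reading after north, and south-west carries a second dose. That gives 34.1% if the second dose equals the first, and I expect less, though I cannot say from these runs how much less.

The forecast, from the reagent side, gives 18.9% at 10 h, north as the best option, 29% after north, which is below the full-dose figure, and 19.2% after south-west, holding that “Fresh reagent should repeat the run on depleted substrates”.

The simulation gives 18.4% at 10 h, and the best option is south-west, with 27.7% after south-west against 18.4% after north.

    starting material + free catalyst ⇌ catalyst intermediate A (K = 77.0 /M, k = 440 /M/s)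
    reagent + catalyst intermediate A → free catalyst + target (k = 11.0 /M/s)
    second substrate + free catalyst ⇌ catalyst intermediate B (K = 53000 /M, k = 92.0 /M/s)
    reagent + catalyst intermediate B → free catalyst + second product (k = 15.0 /M/s)
    free catalyst → spent catalyst (k = 4.40 × 10⁻⁴ /s)

In elm at 10.0 h, spent catalyst stands at >99.9% of the catalyst charged, with 39% of the reagent and 82% of the starting material left. The second charge of free catalyst carries a dose of 0.121, less than the 0.208 read in elm. The reagent side keeps the charge at the start: a neighbour flask, the same recipe with 27 mM of reagent from the beginning, reaches 47.6%, a dose of 0.646, which is 3.11 times D.

The runs stem from a simulated flask on assumed constants, noise included.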